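## Structural features

Neocryptomerin is a biflavone of the C–O–C type: two 2-aryl-4H-chromen-4-one units, each with a benzo ring A, a pyranone ring C and an aryl ring B, six aromatic rings in all. Unit 1 is a 5-hydroxy-7-methoxyflavone whose ring B oxygen at C4' is the bridging ether oxygen. That oxygen is bonded to C6 of ring A of unit 2, a 5,7-dihydroxyflavone with a 4-hydroxyphenyl ring B. The molecule has no stereocentre, so no stereocentres stand next to each other; every selectivity question concerns position or functional group. Fragile points are the two pyranones (opened by hot alkali), the four free phenols (easily oxidised, most of all the 5,6,7-trioxygenated ring A of unit 2), the single O7 methyl ether of unit 1 (which rules out any global dealkylation), and the 5,7-dihydroxy-6-aryloxy array, which hot strong acid can open and reclose to the 8-linked isomer (Wessely–Moser). The real difficulty is the ether carbon C6 of unit 2: flanked by O5 and O7, it would have to come from a hindered 2,6-dioxygenated phenol that is hard to arylate, and the two ortho oxygens make ring closure to a 6- or an 8-linked flavone ambiguous. The plan exploits the fact that in each unit the C4 carbonyl of ring C has exactly one peri C–H, the C5–H of ring A, within reach of a carbonyl-bound metal through a five-membered chelate. Both C5 oxygens can therefore be left out until the end, so ring A of unit 2 descends from a 4-aryloxyresorcinol with one ortho oxygen, which is easy to make and has one preferred acylation site.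

## Logic of the disconnections

18 ⇒ 17. The two O–acetyl bonds on O7 and on the ring B oxygen of unit 2 are cut. These phenols must be electron-poor esters while the C5 positions are oxidised. The skeleton is unchanged, but the oxidation substrate becomes robust. The forward cleavage must be a cold methanolysis that spares both pyranones and gives ring A of unit 2 no chance to isomerise.

17 ⇒ 15 (through 16). The C5–O bonds of unit 1 and of unit 2 are cut and two C–H bonds restored. Each oxygen is peri to a pyranone carbonyl, the one place where a directed C–H oxidation can put it. The gain is large: unit 1 now comes from the 2,4-dioxygenated ketone 7, and ring A of unit 2 loses one of the two oxygens that crowd C6, so the ether and the ring closure become unambiguous. The forward step must oxidise two C–H bonds with complete site selectivity and leave three aryl ethers alone.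

15 ⇒ 14. The same two O–acetyl bonds are cut. Acetylation is placed last so that the phenols stay free through the acid-mediated condensation and a single clean acylation gives a purifiable precursor. The demand is trivial.

14 ⇒ 13. The O1–C2 bond of ring C of unit 2 is cut and the C2=C3 oxidation level is lowered. A flavone maps onto a 2'-hydroxychalcone, so ring C becomes an open enone. The oxidative closure must tolerate three free phenols and the finished unit 1.

13 ⇒ 11 + 12. The Cα=Cβ bond of the enone is cut (aldol). This detaches ring B of unit 2 as the simple aldehyde 12. The condensation must avoid base strong enough to open ring C of unit 1.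

11 ⇒ 10. The aryl–acetyl C–C bond is cut. The carbon in question is ortho to one hydroxyl and para to the other, the natural site of electrophilic acylation. Ring A of unit 2 becomes a plain resorcinol ether. The acylation must go to that one carbon and not to unit 1.

10 ⇒ 9. The two O–benzyl bonds are cut. The resorcinol oxygens need blocking through ether formation, base condensation and iodine oxidation. Hydrogenolysis must spare the C2=C3 bond of the flavone.

9 ⇒ 8. The O1–C2 bond of ring C of unit 1 is cut and C2=C3 reduced to the chalcone level, for the same reason as above. The oxidative closure must not iodinate the electron-rich benzyloxy ring.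

8 ⇒ 6 + 7. The Cα=Cβ bond is cut. Ketone 7 brings ring A of unit 1 with O7 already methylated, so no selective methylation is ever needed. A standard base condensation suffices because no flavone is present yet.

6 ⇒ 4 + 5. The diaryl ether bond on the ring B side (C4'–O) is cut. The para formyl group of 5 activates fluoride displacement, and phenol 4 has only one ortho substituent. The forward step is a plain nucleophilic aromatic substitution.

4 ⇒ 2 (through 3). The phenolic C–O bond is traced back to a formyl C–C bond by oxygen insertion. This fixes the phenol oxygen relative to the two protected oxygens, starting from a cheap aldehyde. The aryl group must migrate in preference to hydride.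

2 ⇒ 1. Two O–benzyl bonds are cut, leading to commercial 1. Both hydroxyls, including the hydrogen-bonded one, must be alkylated.

## Other disconnections considered

Alternative 1: The cut runs through ring B of unit 1 (bonds C3'–C4' and C5'–C6'), so this ring is grown on the bridging oxygen instead of being bought as a benzene. In the forward step the aryl ethynyl ether A2 and methyl coumalate A3 are heated. Inverse-demand Diels–Alder addition across C3 and C6 of the 2-pyranone, then loss of CO2, should give the 4-aryloxybenzoate A1.
- In its favour: the diaryl ether is never made by substitution at a phenol flanked by two oxygens. All three oxygens of ring A of unit 2 are present from the start on a symmetric ring, so a later C-acylation has one outcome. The polarisation of the ynol ether (β-carbon to C6 of A3) should deliver the para benzoate.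
- Against it: A2 must be made from a hindered, air-sensitive phenol via a dichlorovinyl ether and strong base, and aryl ynol ethers hydrate and polymerise easily. After A1 there remain the conversion of the ester into ring C of unit 1, acetal removal, acylation, the whole of unit 2 and a debenzylation.
- Comparison, structure: the alternative carries every oxygen of the target from the outset and needs no late oxidation; on this point it is the better plan. On the 6- versus 8-linkage it is the equal of the chosen plan, since both settle it by construction.
- Comparison, mechanism: a metal-free thermal pericyclic step stands against a catalytic C–H metalation. Both have sound selectivity arguments, but the alternative depends on a labile reagent.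
- Comparison, step economy: roughly fifteen or more steps are estimated against twelve, so the chosen plan is shorter.

Alternative 2: The cut is the C4a–C5 bond of ring A of unit 2. That ring is unfolded into a keto ester chain on a 4-pyranone, the racemic keto ester A5. In the forward step Mg(OMe)2 or NaOMe in methanol should equilibrate A5 to a vinylogous dienolate. Its ring carbon (the future C4a) attacks the ester carbonyl, and the resulting triketone tautomerises to the aromatic ring, giving the benzyl ether A4.
- In its favour: the oxygen pattern and the 6-linkage are written into the chain, because the aryloxy carbon lies between the ketone and ester carbons. There is no ambiguity and no oxidation, and aromatisation drives the closure under mild base.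
- Against it: A5 is an α-aryloxy β-keto ester on a pyranone side chain and needs a long route of its own. It has competing pathways (O-acylation to a pyranopyranone, retro-Claisen cleavage by methoxide, alternative aldol closures). The finished unit 1 with its free 5-hydroxyl must also survive methoxide.
- Comparison, structure: the alternative is the better plan on oxidation-state economy and the equal on regiochemical certainty.
- Comparison, mechanism: an equilibrating ionic condensation with several possible exits stands against a directed metalation with a single reachable C–H. The chosen step is more predictable.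
- Comparison, step economy: one debenzylation follows A4, as one deacetylation follows the chosen key step, so the endgames are equal. The assembly of A5 is estimated to be clearly longer than the ten steps to 15.

Alternative 3: The cut is the C2=C3 bond of both pyranones. In the forward step the bis(acylphosphorane) diester A7 is heated. Each ylide carbon attacks the neighbouring aroyl ester carbonyl and two molecules of Ph3PO are lost, giving the tetrabenzyl ether A6.
- In its favour: both rings C are closed in one neutral thermal operation, at the correct oxidation level and with all oxygens in place. On bonds made per step it is the equal of the chosen key step, and it closes two rings besides. The intramolecular ester olefination of acylphosphoranes is established for chromones.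
- Against it: A7 contains the fully oxygenated, hindered diaryl ether that the chosen plan avoids. The two ortho oxygens of ring A of unit 2 must also be told apart (one as aroyl ester, one as benzyl ether), which brings back the 6- versus 8-problem as a protecting-group problem. Two α-functionalised ketones and two phosphoranes have to be made, and four benzyl ethers must finally be removed without reducing C2=C3.
- Comparison, structure: the alternative needs no oxidation (better) but a much harder ether and oxygen differentiation (worse).
- Comparison, mechanism: the Wittig closure is as reliable as the C–H oxidation and free of oxidant; on functional-group tolerance it is the better step.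
- Comparison, step economy: the preparation of A7 is estimated to be considerably longer than the route to 15, and stoichiometric Ph3PO is formed twice.

Key step: step 11

Remark on numbering: usual flavone numbering is used within each unit; unit 1 is the 7-methoxyflavone, unit 2 the flavone carrying the ether oxygen at C6.

Remark on the structures: 15 and 17 were checked atom by atom against 18. They differ from it only in the two C5 oxygens (15) and the two acetyl groups (15 and 17), and no correction was needed.

## Route

Step 1
Reactants: 1 2,4-dihydroxybenzaldehyde
Product: 2 2,4-bis(benzyloxy)benzaldehyde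
Conditions: BnBr (2.4 equiv), K2CO3, DMF, 60 °C
Reagents that add atoms: benzyl bromide, BrCc1ccccc1
Why: Williamson ether synthesis; with excess halide and warming the hydrogen-bonded 2-hydroxyl should also be alkylated.

Step 2
Reactants: 2 2,4-bis(benzyloxy)benzaldehyde
Product: 4 2,4-bis(benzyloxy)phenol, via 2,4-bis(benzyloxy)phenyl formate 3 (not isolated)
Conditions: mCPBA, CH2Cl2, 0 °C to rt; then NaOH, MeOH/H2O, rt; HCl work-up
Reagents that add atoms: mCPBA, O=C(OO)c1cccc(Cl)c1
Why: Baeyer–Villiger (Dakin-type) oxidation; the electron-rich dialkoxyaryl group migrates in preference to hydride, and the formate is saponified in the same flask.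

Step 3
Reactants: 4 2,4-bis(benzyloxy)phenol; 5 4-fluorobenzaldehyde
Product: 6 4-[2,4-bis(benzyloxy)phenoxy]benzaldehyde
Conditions: K2CO3, DMF, 100 °C, Ar
Reagents that add atoms: none
Why: Nucleophilic aromatic substitution; the para formyl group stabilises the Meisenheimer adduct and the phenoxide has only one ortho substituent, so ether formation should be easy.

Step 4
Reactants: 6 4-[2,4-bis(benzyloxy)phenoxy]benzaldehyde; 7 paeonol (2-hydroxy-4-methoxyacetophenone)
Product: 8 (E)-3-{4-[2,4-bis(benzyloxy)phenoxy]phenyl}-1-(2-hydroxy-4-methoxyphenyl)prop-2-en-1-one
Conditions: KOH, EtOH/THF, rt; then aq. HCl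
Reagents that add atoms: none
Why: Claisen–Schmidt condensation of a methyl ketone with a non-enolisable aldehyde; elimination from the aldol gives the E-enone under thermodynamic control.

Step 5
Reactants: 8 (E)-chalcone
Product: 9 2-{4-[2,4-bis(benzyloxy)phenoxy]phenyl}-7-methoxy-4H-chromen-4-one
Conditions: I2 (10 mol %), DMSO, 130 °C
Reagents that add atoms: none
Why: Iodine/DMSO oxidative cyclisation of a 2'-hydroxychalcone: oxa-Michael closure, then iodination next to the ketone and loss of HI, which DMSO reoxidises; catalytic iodine limits iodination of the benzyloxy ring.

Step 6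
Reactants: 9 bis(benzyl ether) flavone
Product: 10 2-[4-(2,4-dihydroxyphenoxy)phenyl]-7-methoxy-4H-chromen-4-one
Conditions: H2 (1 atm), Pd/C, THF/MeOH, rt
Reagents that add atoms: none
Why: Hydrogenolysis of two benzyl aryl ethers; the aryl-conjugated C2=C3 bond of the flavone, the diaryl ether and the methyl ether should be inert at 1 atm and room temperature.

Step 7
Reactants: 10 resorcinol flavone
Product: 11 2-[4-(5-acetyl-2,4-dihydroxyphenoxy)phenyl]-7-methoxy-4H-chromen-4-one
Conditions: AcOH, BF3·OEt2, 90 °C; then aq. NaOAc
Reagents that add atoms: acetic acid, CC(=O)O
Why: Friedel–Crafts C-acetylation of a resorcinol (Nencki conditions; O-acylation and Fries shift lead to the same ketone) at the carbon ortho to one hydroxyl and para to the other; the position between the hydroxyls is crowded, the carbon next to the aryloxy group is not activated, and the carbonyl-deactivated ring A of unit 1 should not compete.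

Step 8
Reactants: 11 acetophenone flavone; 12 4-hydroxybenzaldehyde
Product: 13 (E)-1-{2,4-dihydroxy-5-[4-(7-methoxy-4-oxo-4H-chromen-2-yl)phenoxy]phenyl}-3-(4-hydroxyphenyl)prop-2-en-1-one
Conditions: BF3·OEt2, 1,4-dioxane, rt; then aq. NaOAc
Reagents that add atoms: none
Why: Acid-mediated Claisen–Schmidt condensation: the boron-bound enol of the o-hydroxyacetophenone adds to the BF3-activated aldehyde and dehydration gives the E-enone; acid is chosen because free phenols are tolerated and hydroxide would put ring C of unit 1 at risk.

Step 9
Reactants: 13 (E)-trihydroxychalcone
Product: 14 7-hydroxy-2-(4-hydroxyphenyl)-6-[4-(7-methoxy-4-oxo-4H-chromen-2-yl)phenoxy]-4H-chromen-4-one (5,5''-dideoxyneocryptomerin)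
Conditions: I2 (10 mol %), DMSO, 120 °C, Ar
Reagents that add atoms: none
Why: Same iodine/DMSO oxidative cyclisation as in step 5; only the hydroxyl ortho to the ketone can close ring C, so the aryloxy group ends at C6, and catalytic iodine in the HI-containing medium keeps iodination of the phenol rings low and reversible.

Step 10
Reactants: 14 5,5''-dideoxyneocryptomerin
Product: 15 4-{7-acetoxy-6-[4-(7-methoxy-4-oxo-4H-chromen-2-yl)phenoxy]-4-oxo-4H-chromen-2-yl}phenyl acetate (5,5''-dideoxyneocryptomerin diacetate)
Conditions: Ac2O, pyridine, DMAP (cat.), rt
Reagents that add atoms: acetic anhydride, CC(=O)OC(C)=O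
Why: O-acetylation of the two phenols, the only nucleophilic sites; the diacetate is electron-poor at both phenol rings and should be soluble and easy to purify.

Step 11
Reactants: 15 5,5''-dideoxyneocryptomerin diacetate
Product: 17 4-{7-acetoxy-5-hydroxy-6-[4-(5-hydroxy-7-methoxy-4-oxo-4H-chromen-2-yl)phenoxy]-4-oxo-4H-chromen-2-yl}phenyl acetate (neocryptomerin diacetate), via 5,5''-bis(trifluoroacetate) 16 (not isolated)
Conditions: [RuCl2(p-cymene)]2 (5 mol %), PhI(OCOCF3)2 (3 equiv), CF3CO2H/(CF3CO)2O, 80 °C; then cold aq. NaHCO3
Reagents that add atoms: [bis(trifluoroacetoxy)iodo]benzene, O=C(OI(OC(=O)C(F)(F)F)c1ccccc1)C(F)(F)F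
Why: Chloride/trifluoroacetate exchange gives an electrophilic divalent ruthenium carboxylate; the C4 carbonyl oxygen of each pyranone binds it, and carboxylate-assisted deprotonation cleaves the peri C5–H to a five-membered ruthenacycle (O=C4–C4a–C5–Ru). The trivalent iodine reagent oxidises this to a tetravalent ruthenium trifluoroacetate, and C–O reductive elimination forms the C5–OCOCF3 bond and returns divalent ruthenium; the cycle runs once on each flavone to give 16, whose two aryl trifluoroacetates are far more labile than the aryl acetates and should be hydrolysed selectively by cold bicarbonate to 17. The closest known reaction is the ruthenium- or palladium-catalysed ketone-directed ortho C–H hydroxylation of aryl ketones, chromones and flavones with trivalent iodine or persulfate oxidants in trifluoroacetic media. No ring is closed and no stereocentre is formed. Site selectivity is needed twice and is secured by geometry: in each unit C5–H is the only C–H that a carbonyl-bound metal can reach through a five-membered chelate (C3–H would need a four-membered one, and the ring B hydrogens are out of reach). Chemoselectivity against oxidation of the aryl ether rings rests on the acetates at O7 and at the ring B oxygen of unit 2 and on the acceptor effect of each pyranone carbonyl on its ring A, and over-oxidation is blocked because each new oxygen emerges as an electron-poor trifluoroacetate and not as a free phenol. Oxidant and catalyst are used in excess so that the C5–H of unit 2, which lies next to the aryloxy group, also reacts.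

Step 12
Reactants: 17 neocryptomerin diacetate
Product: 18 neocryptomerin (5,7-dihydroxy-6-[4-(5-hydroxy-7-methoxy-4-oxo-4H-chromen-2-yl)phenoxy]-2-(4-hydroxyphenyl)-4H-chromen-4-one)
Conditions: K2CO3, MeOH/THF, 0 °C to rt, Ar; then 1 M HCl to pH 5
Reagents that add atoms: none
Why: Base-mediated transesterification of two aryl acetates by methanol; in the cold and under argon the methyl ether, the diaryl ether and both pyranones should be untouched, and no hot acid is used that could shift the ether linkage from C6 to C8.

## Compound list

1 | 2,4-dihydroxybenzaldehyde | O=Cc1ccc(O)cc1O | starting material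
2 | 2,4-bis(benzyloxy)benzaldehyde | O=Cc1ccc(OCc2ccccc2)cc1OCc1ccccc1 | intermediate
3 | 2,4-bis(benzyloxy)phenyl formate | O=COc1ccc(OCc2ccccc2)cc1OCc1ccccc1 | intermediate (not isolated)
4 | 2,4-bis(benzyloxy)phenol | Oc1ccc(OCc2ccccc2)cc1OCc1ccccc1 | intermediate
5 | 4-fluorobenzaldehyde | O=Cc1ccc(F)cc1 | starting material
6 | 4-[2,4-bis(benzyloxy)phenoxy]benzaldehyde | O=Cc1ccc(Oc2ccc(OCc3ccccc3)cc2OCc2ccccc2)cc1 | intermediate
7 | paeonol (2-hydroxy-4-methoxyacetophenone) | COc1ccc(C(C)=O)c(O)c1 | starting material
8 | (E)-3-{4-[2,4-bis(benzyloxy)phenoxy]phenyl}-1-(2-hydroxy-4-methoxyphenyl)prop-2-en-1-one | COc1ccc(C(=O)/C=C/c2ccc(Oc3ccc(OCc4ccccc4)cc3OCc3ccccc3)cc2)c(O)c1 | intermediate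
9 | 2-{4-[2,4-bis(benzyloxy)phenoxy]phenyl}-7-methoxy-4H-chromen-4-one | COc1ccc2c(=O)cc(-c3ccc(Oc4ccc(OCc5ccccc5)cc4OCc4ccccc4)cc3)oc2c1 | intermediate
10 | 2-[4-(2,4-dihydroxyphenoxy)phenyl]-7-methoxy-4H-chromen-4-one | COc1ccc2c(=O)cc(-c3ccc(Oc4ccc(O)cc4O)cc3)oc2c1 | intermediate
11 | 2-[4-(5-acetyl-2,4-dihydroxyphenoxy)phenyl]-7-methoxy-4H-chromen-4-one | COc1ccc2c(=O)cc(-c3ccc(Oc4cc(C(C)=O)c(O)cc4O)cc3)oc2c1 | intermediate
12 | 4-hydroxybenzaldehyde | O=Cc1ccc(O)cc1 | starting material
13 | (E)-1-{2,4-dihydroxy-5-[4-(7-methoxy-4-oxo-4H-chromen-2-yl)phenoxy]phenyl}-3-(4-hydroxyphenyl)prop-2-en-1-one | COc1ccc2c(=O)cc(-c3ccc(Oc4cc(C(=O)/C=C/c5ccc(O)cc5)c(O)cc4O)cc3)oc2c1 | intermediate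
14 | 5,5''-dideoxyneocryptomerin | COc1ccc2c(=O)cc(-c3ccc(Oc4cc5c(=O)cc(-c6ccc(O)cc6)oc5cc4O)cc3)oc2c1 | intermediate
15 | 5,5''-dideoxyneocryptomerin diacetate | COc1ccc2c(=O)cc(-c3ccc(Oc4cc5c(=O)cc(-c6ccc(OC(C)=O)cc6)oc5cc4OC(C)=O)cc3)oc2c1 | intermediate (key-step precursor)
16 | neocryptomerin diacetate 5,5''-bis(trifluoroacetate) | COc1cc(OC(=O)C(F)(F)F)c2c(=O)cc(-c3ccc(Oc4c(OC(C)=O)cc5oc(-c6ccc(OC(C)=O)cc6)cc(=O)c5c4OC(=O)C(F)(F)F)cc3)oc2c1 | intermediate (not isolated)
17 | neocryptomerin diacetate | COc1cc(O)c2c(=O)cc(-c3ccc(Oc4c(OC(C)=O)cc5oc(-c6ccc(OC(C)=O)cc6)cc(=O)c5c4O)cc3)oc2c1 | intermediate (key-step product)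
18 | neocryptomerin | COc1cc(O)c2c(=O)cc(-c3ccc(Oc4c(O)cc5oc(-c6ccc(O)cc6)cc(=O)c5c4O)cc3)oc2c1 | target

## Step count and least certain steps

Total step count: 12. Longest linear sequence: 12 steps, from 1 to 18; 5, 7 and 12 enter as purchased materials.

**Step 11 (key step).** Three things may go wrong. The second hydroxylation may be incomplete, because the C5–H of unit 2 is flanked by the aryloxy group and its metalation should be slower. The trivalent iodine reagent may oxidise the diaryl ether rings by one-electron transfer in the strong acid. The acetates may exchange with the trifluoroacetic medium and be lost on work-up; this last process is harmless, since step 12 removes every ester and all such material converges on 18. Fallback, from 15 back to 17 in two operations, replacing the acidic oxidising medium by C–B bond formation under neutral conditions: ketone-directed iridium-catalysed peri C–H borylation of both units ([Ir(OMe)(cod)]2, AsPh3, B2pin2, mesitylene, 120 °C) would give the 5,5''-bis(pinacolboronate) F1. Oxidation of both C–B bonds with KHSO5 (as Oxone, 2KHSO5·KHSO4·K2SO4) in acetone/water at room temperature, which leaves aryl acetates alone, would then give 17.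

**Step 9.** Iodination or oxidative coupling of the free phenol rings may compete with the dehydrogenation at 120 °C, and the polar chalcone and product may dissolve poorly. Fallback, from 13 to 15 in three operations without iodine, bypassing 14 and step 10: NaOAc in ethanol at reflux should close 13 by oxa-Michael addition to the racemic flavanone F2. Ac2O/pyridine would give its diacetate F3, and DDQ in dioxane at reflux would dehydrogenate C2–C3 of the protected flavanone to give 15 directly.

**Step 8.** The condensation may be sluggish because 12 is a deactivated, vinylogous-acid aldehyde. The phenolic aldehyde may oligomerise under acid. The product may partly close to its ring-closed isomer; this last process does no harm, since both forms are oxidised to the same flavone. Fallback, from 11 to 14 in two operations, replacing the chalcone route (steps 8 and 9) by an acylation and cyclodehydration that needs no oxidant: 11 is converted into its trianion with LiN(SiMe3)2 (5 equiv) in THF at −78 °C and C-acylated with 4-(tert-butyldimethylsilyloxy)benzoyl chloride F4, made from 4-hydroxybenzoic acid by silylation and treatment with oxalyl chloride. This would give the β-diketone F5. Heating F5 in AcOH with catalytic H2SO4 at 95 °C should close ring C and remove the silyl group to give 14.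

**Step 7.** The reaction may stop at O-acylation with incomplete Fries shift, some acylation may occur between the two hydroxyls, or the air-sensitive resorcinol 10 may degrade at 90 °C in strong Lewis acid. Fallback, from 9 to 11 in two operations, acylating before the phenols are set free: Friedel–Crafts acetylation of the bis(benzyl ether) 9 with AcCl and SnCl4 in CH2Cl2 at −20 °C should go para to one benzyloxy group and ortho to the other, giving the ketone F6. Hydrogenolysis (H2, Pd/C) then gives 11. Any loss of the benzyl group next to the new ketone under the Lewis acid would not matter, since both benzyl groups are removed in the next operation.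

## Further compounds

F1 | step 11 | 5,5''-bis(4,4,5,5-tetramethyl-1,3,2-dioxaborolan-2-yl) derivative of 15 | COc1cc(B2OC(C)(C)C(C)(C)O2)c2c(=O)cc(-c3ccc(Oc4c(OC(C)=O)cc5oc(-c6ccc(OC(C)=O)cc6)cc(=O)c5c4B4OC(C)(C)C(C)(C)O4)cc3)oc2c1
F2 | step 9 | racemic 7-hydroxy-2-(4-hydroxyphenyl)-6-[4-(7-methoxy-4-oxo-4H-chromen-2-yl)phenoxy]chroman-4-one | COc1ccc2c(=O)cc(-c3ccc(Oc4cc5C(=O)CC(c6ccc(O)cc6)Oc5cc4O)cc3)oc2c1
F3 | step 9 | racemic 4-{7-acetoxy-6-[4-(7-methoxy-4-oxo-4H-chromen-2-yl)phenoxy]-4-oxochroman-2-yl}phenyl acetate | COc1ccc2c(=O)cc(-c3ccc(Oc4cc5C(=O)CC(c6ccc(OC(C)=O)cc6)Oc5cc4OC(C)=O)cc3)oc2c1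
F4 | step 8 | 4-(tert-butyldimethylsilyloxy)benzoyl chloride | CC(C)(C)[Si](C)(C)Oc1ccc(C(Cl)=O)cc1
F5 | step 8 | 1-{2,4-dihydroxy-5-[4-(7-methoxy-4-oxo-4H-chromen-2-yl)phenoxy]phenyl}-3-[4-(tert-butyldimethylsilyloxy)phenyl]propane-1,3-dione | COc1ccc2c(=O)cc(-c3ccc(Oc4cc(C(=O)CC(=O)c5ccc(O[Si](C)(C)C(C)(C)C)cc5)c(O)cc4O)cc3)oc2c1
F6 | step 7 | 2-{4-[5-acetyl-2,4-bis(benzyloxy)phenoxy]phenyl}-7-methoxy-4H-chromen-4-one | COc1ccc2c(=O)cc(-c3ccc(Oc4cc(C(C)=O)c(OCc5ccccc5)cc4OCc4ccccc4)cc3)oc2c1
A1 | alternative 1 | methyl 4-[2,6-bis(benzyloxy)-4-(methoxymethoxy)phenoxy]benzoate | COC(=O)c1ccc(Oc2c(OCc3ccccc3)cc(OCOC)cc2OCc2ccccc2)cc1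
A2 | alternative 1 | 1,3-bis(benzyloxy)-2-(ethynyloxy)-5-(methoxymethoxy)benzene | C#COc1c(OCc2ccccc2)cc(OCOC)cc1OCc1ccccc1
A3 | alternative 1 | methyl coumalate (methyl 2-oxo-2H-pyran-5-carboxylate) | COC(=O)c1ccc(=O)oc1
A4 | alternative 2 | neocryptomerin benzyl ether (benzyl on the ring B oxygen of unit 2) | COc1cc(O)c2c(=O)cc(-c3ccc(Oc4c(O)cc5oc(-c6ccc(OCc7ccccc7)cc6)cc(=O)c5c4O)cc3)oc2c1
A5 | alternative 2 | racemic methyl 4-{6-[4-(benzyloxy)phenyl]-4-oxo-4H-pyran-2-yl}-2-[4-(5-hydroxy-7-methoxy-4-oxo-4H-chromen-2-yl)phenoxy]-3-oxobutanoate | COC(=O)C(Oc1ccc(-c2cc(=O)c3c(O)cc(OC)cc3o2)cc1)C(=O)Cc1cc(=O)cc(-c2ccc(OCc3ccccc3)cc2)o1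
A6 | alternative 3 | neocryptomerin tetrabenzyl ether | COc1cc(OCc2ccccc2)c2c(=O)cc(-c3ccc(Oc4c(OCc5ccccc5)cc5oc(-c6ccc(OCc7ccccc7)cc6)cc(=O)c5c4OCc4ccccc4)cc3)oc2c1
A7 | alternative 3 | 3-(benzyloxy)-5-methoxy-2-[(triphenylphosphoranylidene)acetyl]phenyl 4-{2,6-bis(benzyloxy)-4-{[4-(benzyloxy)benzoyl]oxy}-3-[(triphenylphosphoranylidene)acetyl]phenoxy}benzoate | COc1cc(OCc2ccccc2)c(C(=O)C=P(c2ccccc2)(c2ccccc2)c2ccccc2)c(OC(=O)c2ccc(Oc3c(OCc4ccccc4)cc(OC(=O)c4ccc(OCc5ccccc5)cc4)c(C(=O)C=P(c4ccccc4)(c4ccccc4)c4ccccc4)c3OCc3ccccc3)cc2)c1
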